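**Retrosynthetic overview**
1. Target 15 ⇐ hydrolysis of the two quinone methyl ethers of 13.
2. 13 ⇐ two-fold decarboxylative radical C–H phenethylation of biquinone 10 with 3-phenylpropanoic acid 11.
3. 10 ⇐ one thermolysis of the butadiyne-bridged bis(4-hydroxycyclobutenone) 8: both quinone rings (ring A and ring B) form together by a double Moore ring expansion, and the old diyne σ-bond becomes the biaryl bond.
4. 8 ⇐ dilithiobutadiyne (from hexachlorobutadiene 5) + 2 × cyclobutenedione 4; 4 ⇐ dimethyl squarate 1 + MeLi.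
5. Ring order: the purchased four-membered ring is carried to step 3, where rings A and B are made at once; no further ring is formed.

Assumption: the target SMILES has no stereodescriptor and no stereogenic centre, and the configuration of the hindered biquinone axis is not specified, so no stereocontrol is needed and the compound is made as drawn.
Assumption: lithium or sodium salts that are only protonated in the work-up are counted with their neutral form.

**Route**

Step 1
Reactants: 1 3,4-dimethoxycyclobut-3-ene-1,2-dione (dimethyl squarate)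
Product: 4 3-methoxy-4-methylcyclobut-3-ene-1,2-dione, via lithium alkoxide adduct 2 (not isolated), via trifluoroacetate ester 3 (not isolated)
Conditions: MeLi (1.05 equiv), THF, −78 °C; (CF3CO)2O (1.2 equiv), −78 °C; H2O, −78 °C → rt
Reagents that add atoms: methyllithium, [Li]C; water, O
Why: 1,2-addition of MeLi to one squarate carbonyl, O-trifluoroacetylation and hydrolytic 1,3-carbonyl transposition with loss of methanol is the standard Moore–Liebeskind squarate alkylation, and the transient carbinol stereocentre becomes sp2 in the product.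

Step 2
Reactants: 4 3-methoxy-4-methylcyclobut-3-ene-1,2-dione (2.05 equiv); 5 hexachlorobuta-1,3-diene (1.0 equiv)
Product: 8 4,4'-(buta-1,3-diyne-1,4-diyl)bis(4-hydroxy-3-methoxy-2-methylcyclobut-2-en-1-one), via dilithiobutadiyne 6 (not isolated), via lithium monoadduct 7 (not isolated)
Conditions: 5, n-BuLi (3.95 equiv), THF, −78 °C → rt, 2 h; then 4, THF, −78 °C, 1 h; sat. aq NH4Cl, −78 °C → rt
Reagents that add atoms: none
Why: Four-fold Cl/Li exchange–elimination of hexachlorobutadiene gives the dilithium diacetylide, which undergoes acetylide 1,2-addition at the ketone-like carbonyl next to the methoxy-bearing carbon (not the vinylogous-ester carbonyl) of each dione; the two carbinol centres form as a meso/dl mixture, which is irrelevant because both become sp2 in step 3.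

Step 3
Reactants: 8 4,4'-(buta-1,3-diyne-1,4-diyl)bis(4-hydroxy-3-methoxy-2-methylcyclobut-2-en-1-one)
Product: 10 5,5'-dimethoxy-6,6'-dimethyl-2,2'-bi(1,4-benzoquinone), via alkynyl monoquinone 9 (not isolated)
Conditions: PhMe (0.01 M, degassed), 110 °C, 1–2 h, Ar, dark
Reagents that add atoms: none
Why: Proposed new method: a two-fold Moore rearrangement across a butadiyne tether, in which each 4-alkynyl-4-hydroxycyclobutenone opens by 4π-electrocyclic ring opening (hydroxyl rotating outward) to an enynylketene that closes onto the distal alkyne carbon to a phenoxyl/aryl diradical, quenched by transfer of the hydroxyl hydrogen to give the quinone directly without an oxidant, the first quinone then serving as the aryl-type alkyne substituent for the second closure so that rings A and B and the biaryl bond arise in one isomerisation with no by-product; the closest known reaction is the Moore cyclisation of single 4-alkynyl-4-hydroxycyclobutenones to 1,4-benzoquinones.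

Step 4
Reactants: 10 5,5'-dimethoxy-6,6'-dimethyl-2,2'-bi(1,4-benzoquinone); 11 3-phenylpropanoic acid (4 equiv)
Product: 13 5,5'-dimethoxy-6,6'-dimethyl-3,3'-bis(2-phenylethyl)-2,2'-bi(1,4-benzoquinone), via monoalkylated biquinone 12 (not isolated)
Conditions: AgNO3 (0.4 equiv), (NH4)2S2O8 (4 equiv, portionwise), MeCN/H2O 1:1, 70 °C
Reagents that add atoms: none
Why: Jacobsen–Torssell (Minisci-type) decarboxylative alkylation, in which divalent silver formed from AgNO3 and persulfate oxidises the acid to the nucleophilic 2-phenylethyl radical, which adds at the only unsubstituted quinone carbon of each ring, and oxidation of the adduct radical restores the quinone, so regiochemistry is forced.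

Step 5
Reactants: 13 5,5'-dimethoxy-6,6'-dimethyl-3,3'-bis(2-phenylethyl)-2,2'-bi(1,4-benzoquinone)
Product: 15 5,5'-dihydroxy-6,6'-dimethyl-3,3'-bis(2-phenylethyl)-2,2'-bi(1,4-benzoquinone), via monomethyl ether 14 (not isolated)
Conditions: 1 M aq NaOH (6 equiv), MeOH/THF, 0 °C → rt, Ar; then 1 M HCl
Reagents that add atoms: sodium hydroxide, [Na+].[OH-]
Why: Vinylogous ester saponification (addition–elimination of hydroxide at the methoxy-bearing quinone carbon) gives the stabilised hydroxyquinone anion, which resists further attack and is protonated on acidification; no stereocentre is involved.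

**Compound list**
1 | 3,4-dimethoxycyclobut-3-ene-1,2-dione (dimethyl squarate) | COC1=C(OC)C(=O)C1=O | starting material
2 | lithium alkoxide adduct: lithium 2,3-dimethoxy-1-methyl-4-oxocyclobut-2-en-1-olate (racemic, not isolated) | [Li+].CC1([O-])C(OC)=C(OC)C1=O | intermediate
3 | trifluoroacetate ester: 2,3-dimethoxy-1-methyl-4-oxocyclobut-2-en-1-yl trifluoroacetate (racemic, not isolated) | CC1(OC(=O)C(F)(F)F)C(OC)=C(OC)C1=O | intermediate
4 | 3-methoxy-4-methylcyclobut-3-ene-1,2-dione | COC1=C(C)C(=O)C1=O | intermediate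
5 | hexachlorobuta-1,3-diene | ClC(Cl)=C(Cl)C(Cl)=C(Cl)Cl | starting material
6 | dilithiobutadiyne: 1,4-dilithiobuta-1,3-diyne (not isolated) | [Li]C#CC#C[Li] | intermediate
7 | lithium monoadduct: lithium 1-(4-lithiobuta-1,3-diyn-1-yl)-2-methoxy-3-methyl-4-oxocyclobut-2-en-1-olate (racemic, not isolated) | [Li+].[Li]C#CC#CC1([O-])C(OC)=C(C)C1=O | intermediate
8 | 4,4'-(buta-1,3-diyne-1,4-diyl)bis(4-hydroxy-3-methoxy-2-methylcyclobut-2-en-1-one) (meso/dl mixture) | CC1=C(OC)C(O)(C#CC#CC2(O)C(OC)=C(C)C2=O)C1=O | intermediate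
9 | alkynyl monoquinone: 2-[(1-hydroxy-2-methoxy-3-methyl-4-oxocyclobut-2-en-1-yl)ethynyl]-5-methoxy-6-methyl-1,4-benzoquinone (racemic, not isolated) | CC1=C(OC)C(=O)C=C(C#CC2(O)C(OC)=C(C)C2=O)C1=O | intermediate
10 | 5,5'-dimethoxy-6,6'-dimethyl-2,2'-bi(1,4-benzoquinone) (= 4,4'-dimethoxy-5,5'-dimethyl-[1,1'-bi(cyclohexa-1,4-diene)]-3,3',6,6'-tetrone) | CC1=C(OC)C(=O)C=C(C2=CC(=O)C(OC)=C(C)C2=O)C1=O | intermediate
11 | 3-phenylpropanoic acid | OC(=O)CCc1ccccc1 | starting material
12 | monoalkylated biquinone: 5,5'-dimethoxy-6,6'-dimethyl-3-(2-phenylethyl)-2,2'-bi(1,4-benzoquinone) (not isolated) | CC1=C(OC)C(=O)C(CCc2ccccc2)=C(C2=CC(=O)C(OC)=C(C)C2=O)C1=O | intermediate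
13 | 5,5'-dimethoxy-6,6'-dimethyl-3,3'-bis(2-phenylethyl)-2,2'-bi(1,4-benzoquinone) | CC1=C(OC)C(=O)C(CCc2ccccc2)=C(C2=C(CCc3ccccc3)C(=O)C(OC)=C(C)C2=O)C1=O | intermediate
14 | monomethyl ether: 5-hydroxy-5'-methoxy-6,6'-dimethyl-3,3'-bis(2-phenylethyl)-2,2'-bi(1,4-benzoquinone) (not isolated) | CC1=C(O)C(=O)C(CCc2ccccc2)=C(C2=C(CCc3ccccc3)C(=O)C(OC)=C(C)C2=O)C1=O | intermediate
15 | 5,5'-dihydroxy-6,6'-dimethyl-3,3'-bis(2-phenylethyl)-2,2'-bi(1,4-benzoquinone) (CNP0136737.0) | CC1=C(O)C(=O)C(CCc2ccccc2)=C(C2=C(CCc3ccccc3)C(=O)C(O)=C(C)C2=O)C1=O | target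

**Totals**
Total step count: 5. Longest linear sequence: 5 steps (1 → 4 → 8 → 10 → 13 → 15); 5 and 11 are purchased and enter directly.

**Steps most likely to fail, with fallbacks**

Step 3 (double Moore ring expansion). The diradical can close to a five-membered ring (2-alkylidenecyclopentene-1,3-dione) instead of the quinone. Radical-stabilising alkyne substituents favour that path, and here the substituent is first an alkynyl and then a quinonyl group. The fallback replaces the diradical closure by a pericyclic one and sets out from 8. Semi-hydrogenation (H2 1 atm, Pd/CaCO3 poisoned with Pb(OAc)2, quinoline, EtOAc) gives 4,4'-[(1Z,3Z)-buta-1,3-diene-1,4-diyl]bis(4-hydroxy-3-methoxy-2-methylcyclobut-2-en-1-one) F1. Heating F1 in toluene at 110 °C opens each four-membered ring to a dienylketene, which closes by 6π-electrocyclisation (no five-ring alternative) and tautomerises. This still builds both rings in one operation and gives 4,4'-dimethoxy-3,3'-dimethyl-[1,1'-biphenyl]-2,2',5,5'-tetrol F2. Oxidation with Ag2O (Et2O, rt) returns to the route at 10.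

Step 4 (two-fold radical phenethylation). Each new C–C bond is made next to the biaryl axis, so the second alkylation may stall at 12, and persulfate can over-oxidise benzylic positions. The fallback sets out from 10. Bromine (CHCl3, 0 °C → rt, addition then loss of HBr) gives 3,3'-dibromo-5,5'-dimethoxy-6,6'-dimethyl-2,2'-bi(1,4-benzoquinone) F3. Stille coupling with (E)-tributyl(2-phenylethenyl)stannane (Pd(PPh3)4, CuI, dioxane, 90 °C) gives 5,5'-dimethoxy-6,6'-dimethyl-3,3'-bis[(E)-2-phenylethenyl]-2,2'-bi(1,4-benzoquinone) F4. Hydrogenation (H2, Pd/C, EtOAc) saturates both alkenes and reduces the quinones to 4,4'-dimethoxy-3,3'-dimethyl-6,6'-bis(2-phenylethyl)-[1,1'-biphenyl]-2,2',5,5'-tetrol F5. Oxidation with Ag2O returns to the route at 13.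

Step 2 (double addition of dilithiobutadiyne). The dilithium diacetylide is poorly soluble, the reaction may stop at monoadduct 7, and any residual n-BuLi adds a butyl group to 4. The fallback builds the diyne by C(sp)–C(sp) coupling instead and sets out from 4. Ethynylmagnesium bromide (HC≡CMgBr, THF, −78 °C; aq NH4Cl) adds at the same carbonyl to give 4-ethynyl-4-hydroxy-3-methoxy-2-methylcyclobut-2-en-1-one F6. Hay oxidative homocoupling (CuCl, TMEDA, O2, acetone, rt) returns to the route at 8.

**Further compounds**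
F1 | step 3 | 4,4'-[(1Z,3Z)-buta-1,3-diene-1,4-diyl]bis(4-hydroxy-3-methoxy-2-methylcyclobut-2-en-1-one) | CC1=C(OC)C(O)(/C=C\C=C/C2(O)C(OC)=C(C)C2=O)C1=O
F2 | step 3 | 4,4'-dimethoxy-3,3'-dimethyl-[1,1'-biphenyl]-2,2',5,5'-tetrol | Cc1c(OC)c(O)cc(-c2cc(O)c(OC)c(C)c2O)c1O
F3 | step 4 | 3,3'-dibromo-5,5'-dimethoxy-6,6'-dimethyl-2,2'-bi(1,4-benzoquinone) | CC1=C(OC)C(=O)C(Br)=C(C2=C(Br)C(=O)C(OC)=C(C)C2=O)C1=O
F4 | step 4 | 5,5'-dimethoxy-6,6'-dimethyl-3,3'-bis[(E)-2-phenylethenyl]-2,2'-bi(1,4-benzoquinone) | CC1=C(OC)C(=O)C(/C=C/c2ccccc2)=C(C2=C(/C=C/c3ccccc3)C(=O)C(OC)=C(C)C2=O)C1=O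
F5 | step 4 | 4,4'-dimethoxy-3,3'-dimethyl-6,6'-bis(2-phenylethyl)-[1,1'-biphenyl]-2,2',5,5'-tetrol | Cc1c(OC)c(O)c(CCc2ccccc2)c(-c2c(CCc3ccccc3)c(O)c(OC)c(C)c2O)c1O
F6 | step 2 | 4-ethynyl-4-hydroxy-3-methoxy-2-methylcyclobut-2-en-1-one | CC1=C(OC)C(O)(C#C)C1=O
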